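Retrosynthesis: cut C3=C4 (olefination of a C4 aldehyde that comes from a vinyl group). Then contract the oxocane by cutting O–C12 and the C9–OAc bond while re-forming O–C9, which leads back to a C6–O–C9 oxolane with a C10 acetate and a C12–C13 cis-epoxide. Then cut C11–C12 (alkynide + terminal epoxide), O–C9 (epoxide-opening etherification), C8–C9 (acetylide + triflate) and C4–C5 (vinyl cuprate + triflate).
Forward: C4 and then C9–C11 are joined to the C5–C8 unit of D-threitol acetonide and the oxolane closes. But-1-yne then adds C12–C15, the ring oxygen bonds to C12 to give a transient second five-membered ring, loss of O–C9 merges both rings into the oxocane, and C1–C3 are attached last.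
Stereochemistry: C6 and C7 come from D-threitol; C9 and C10 from a Sharpless epoxidation (C9 inverted at oxolane closure and again in the ring expansion); C12 and C13 from a hydroxyl-directed epoxidation of a Z-alkene (C12 inverted in the ring expansion); 3Z from a Peterson olefination.
The directed epoxidation is expected to be 1,3-syn selective, whereas the ring expansion needs the epoxide 1,3-anti to the C10 acetate. It is therefore run on the C10 epimer (one Mitsunobu inversion before it), and the acetate is installed by a second Mitsunobu inversion.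
Enabling feature: in the oxocane (O, C6, C7, C8, C9, C10, C11, C12) the acetoxy carbon C9 is the fourth atom from oxygen in both directions, its neighbour C10 bears a trans acetate, and C12 bears the exocyclic C13 oxygen. O–C9 can therefore be a bond that exists only in the oxolane and in a bicyclic oxonium ion built from a C12–C13 epoxide.

Key step: step 19

Remark on numbering: C1–C15 are the chain atoms of the target (C1 = alkyne CH); the ring oxygen joins C6 and C12.
Assumption: water opens the acetoxonium ion of step 19 to a hydroxy acetate, drawn as the C10 acetate; the C9 acetate regioisomer (or a C13 acetate formed through an ortho ester) would give the same triacetate in step 20.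

Step 1
Reactants: 1 (4R,5R)-2,2-dimethyl-1,3-dioxolane-4,5-dimethanol
Product: 2 [(4R,5R)-5-({[tert-butyl(dimethyl)silyl]oxy}methyl)-2,2-dimethyl-1,3-dioxolan-4-yl]methanol
Conditions: NaH (1.0 equiv), THF, 0 °C; then TBSCl (1.0 equiv), rt
Reagents that add atoms: tert-butyldimethylsilyl chloride, CC(C)(C)[Si](C)(C)Cl
Why: O-silylation of the monosodium alkoxide of a C2-symmetric diol should stop at the mono-ether, and because the two hydroxyls are homotopic only one mono-ether exists and no stereocentre is touched.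

Step 2
Reactants: 2 [(4R,5R)-5-({[tert-butyl(dimethyl)silyl]oxy}methyl)-2,2-dimethyl-1,3-dioxolan-4-yl]methanol
Product: 3 [(4R,5R)-5-({[tert-butyl(dimethyl)silyl]oxy}methyl)-2,2-dimethyl-1,3-dioxolan-4-yl]methyl trifluoromethanesulfonate
Conditions: Tf2O, 2,6-lutidine, CH2Cl2, −78 °C; used crude
Reagents that add atoms: trifluoromethanesulfonic anhydride, O=S(=O)(OS(=O)(=O)C(F)(F)F)C(F)(F)F
Why: O-sulfonylation of the primary alcohol at low temperature gives the triflate, the leaving group that allows fast SN2 coupling at a carbon next to the dioxolane.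

Step 3
Reactants: 3 [(4R,5R)-5-({[tert-butyl(dimethyl)silyl]oxy}methyl)-2,2-dimethyl-1,3-dioxolan-4-yl]methyl trifluoromethanesulfonate; 4 vinylmagnesium bromide
Product: 5 tert-butyl(dimethyl){[(4R,5R)-2,2-dimethyl-5-(prop-2-en-1-yl)-1,3-dioxolan-4-yl]methoxy}silane
Conditions: 4 (3 equiv), CuI (10 mol %), THF, −40 → 0 °C
Reagents that add atoms: vinylmagnesium bromide (4), C=C[Mg]Br
Why: Copper-catalysed Grignard cross-coupling (SN2 displacement of a primary triflate by a vinyl cuprate) forms C4–C5 without touching the two stereocentres.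

Step 4
Reactants: 5 tert-butyl(dimethyl){[(4R,5R)-2,2-dimethyl-5-(prop-2-en-1-yl)-1,3-dioxolan-4-yl]methoxy}silane
Product: 6 [(4R,5R)-2,2-dimethyl-5-(prop-2-en-1-yl)-1,3-dioxolan-4-yl]methanol
Conditions: Bu4NF, THF, 0 °C → rt
Reagents that add atoms: none
Why: Fluoride-mediated desilylation frees the second primary alcohol, and the acetonide and alkene are inert to fluoride.

Step 5
Reactants: 6 [(4R,5R)-2,2-dimethyl-5-(prop-2-en-1-yl)-1,3-dioxolan-4-yl]methanol
Product: 7 [(4R,5R)-2,2-dimethyl-5-(prop-2-en-1-yl)-1,3-dioxolan-4-yl]methyl trifluoromethanesulfonate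
Conditions: Tf2O, 2,6-lutidine, CH2Cl2, −78 °C; used crude
Reagents that add atoms: trifluoromethanesulfonic anhydride, O=S(=O)(OS(=O)(=O)C(F)(F)F)C(F)(F)F
Why: O-sulfonylation as in step 2 activates C8 for acetylide alkylation.

Step 6
Reactants: 7 [(4R,5R)-2,2-dimethyl-5-(prop-2-en-1-yl)-1,3-dioxolan-4-yl]methyl trifluoromethanesulfonate; 8 tert-butyl(dimethyl)(prop-2-yn-1-yloxy)silane
Product: 9 tert-butyl(dimethyl)({4-[(4R,5R)-2,2-dimethyl-5-(prop-2-en-1-yl)-1,3-dioxolan-4-yl]but-2-yn-1-yl}oxy)silane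
Conditions: 8 (1.5 equiv), n-BuLi, THF, −78 °C; then 7, DMPU, −78 → 0 °C
Reagents that add atoms: tert-butyl(dimethyl)(prop-2-yn-1-yloxy)silane (8), C#CCO[Si](C)(C)C(C)(C)C
Why: SN2 alkylation of a lithium acetylide by a primary triflate forms C8–C9, and the propargylic oxygen is carried as a silyl ether so that it can later be freed without acid while the acetonide is present.

Step 7
Reactants: 9 tert-butyl(dimethyl)({4-[(4R,5R)-2,2-dimethyl-5-(prop-2-en-1-yl)-1,3-dioxolan-4-yl]but-2-yn-1-yl}oxy)silane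
Product: 10 4-[(4R,5R)-2,2-dimethyl-5-(prop-2-en-1-yl)-1,3-dioxolan-4-yl]but-2-yn-1-ol
Conditions: Bu4NF, THF, 0 °C → rt
Reagents that add atoms: none
Why: Fluoride desilylation gives the free propargylic alcohol that the next reduction needs as its directing group.

Step 8
Reactants: 10 4-[(4R,5R)-2,2-dimethyl-5-(prop-2-en-1-yl)-1,3-dioxolan-4-yl]but-2-yn-1-ol
Product: 11 (2E)-4-[(4R,5R)-2,2-dimethyl-5-(prop-2-en-1-yl)-1,3-dioxolan-4-yl]but-2-en-1-ol
Conditions: NaAlH2(OCH2CH2OMe)2 (Red-Al), THF, 0 °C → rt; aqueous Rochelle salt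
Reagents that add atoms: none
Why: Alkoxide-directed trans-hydroalumination of a propargylic alcohol followed by protonolysis should give only the E-allylic alcohol, and the isolated terminal alkene is not reduced.

Step 9
Reactants: 11 (2E)-4-[(4R,5R)-2,2-dimethyl-5-(prop-2-en-1-yl)-1,3-dioxolan-4-yl]but-2-en-1-ol
Product: 12 [(2R,3R)-3-{[(4R,5R)-2,2-dimethyl-5-(prop-2-en-1-yl)-1,3-dioxolan-4-yl]methyl}oxiran-2-yl]methanol
Conditions: Ti(OiPr)4 (10 mol %), D-(−)-diethyl tartrate (12 mol %), t-BuOOH, 4 Å molecular sieves, CH2Cl2, −20 °C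
Reagents that add atoms: tert-butyl hydroperoxide, CC(C)(C)OO
Why: Sharpless asymmetric epoxidation, in which the titanium D-tartrate complex delivers the peroxide oxygen to the face of the E-allylic alcohol that gives the (2R,3R)-epoxy alcohol (C9 R, C10 R) under reagent control, while the terminal alkene has no allylic hydroxyl and stays.

Step 10
Reactants: 12 [(2R,3R)-3-{[(4R,5R)-2,2-dimethyl-5-(prop-2-en-1-yl)-1,3-dioxolan-4-yl]methyl}oxiran-2-yl]methanol
Product: 14 (2R,3R,5S)-5-[(1R)-1,2-dihydroxyethyl]-2-(prop-2-en-1-yl)oxolan-3-ol (2,5-trans oxolane triol), via epoxy triol 13 (not isolated)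
Conditions: camphor-10-sulfonic acid (0.1 equiv), MeOH, 0 °C → rt
Reagents that add atoms: none
Why: Acid-catalysed transketalisation removes the acetonide, and the freed C6 hydroxyl opens the protonated epoxide at C9 in a 5-exo-tet etherification with inversion (preferred over 6-endo attack at C10 and over any closure by the C7 hydroxyl), which sets C9 as S, keeps C10 as R and gives the 2,5-trans oxolane.

Step 11
Reactants: 14 (2R,3R,5S)-5-[(1R)-1,2-dihydroxyethyl]-2-(prop-2-en-1-yl)oxolan-3-ol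
Product: 16 (2R,3R,5S)-5-[(2R)-oxiran-2-yl]-2-(prop-2-en-1-yl)oxolan-3-ol, via primary tosylate 15 (not isolated)
Conditions: Bu2SnO (2 mol %), TsCl (1.05 equiv), Et3N, CH2Cl2, 0 °C → rt; then K2CO3, MeOH, rt
Reagents that add atoms: none
Why: Stannylene-acetal-catalysed sulfonylation selects the primary hydroxyl of the 1,2-diol, and the C10 alkoxide then displaces the tosylate in a Williamson epoxide closure with retention at C10; the C7 hydroxyl is trans to the side chain across the ring and cannot take part.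

Step 12
Reactants: 16 (2R,3R,5S)-5-[(2R)-oxiran-2-yl]-2-(prop-2-en-1-yl)oxolan-3-ol
Product: 17 tert-butyl(dimethyl){[(2R,3R,5S)-5-[(2R)-oxiran-2-yl]-2-(prop-2-en-1-yl)oxolan-3-yl]oxy}silane
Conditions: TBSCl, imidazole, DMF, rt
Reagents that add atoms: tert-butyldimethylsilyl chloride, CC(C)(C)[Si](C)(C)Cl
Why: Imidazole-catalysed silylation protects the only free hydroxyl (C7) as an ether that should survive the base, the Mitsunobu conditions and the low-temperature Lewis acid used later.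

Step 13
Reactants: 17 tert-butyl(dimethyl){[(2R,3R,5S)-5-[(2R)-oxiran-2-yl]-2-(prop-2-en-1-yl)oxolan-3-yl]oxy}silane; 18 but-1-yne
Product: 19 (1R)-1-[(2S,4R,5R)-4-{[tert-butyl(dimethyl)silyl]oxy}-5-(prop-2-en-1-yl)oxolan-2-yl]hex-3-yn-1-ol
Conditions: 18 (3 equiv), n-BuLi, THF, −78 °C; BF3·OEt2; then 17, −78 °C
Reagents that add atoms: but-1-yne (18), CCC#C
Why: BF3-assisted SN2 opening of a terminal epoxide by an alkynyllithium occurs at the unsubstituted carbon C11, forms C11–C12 and leaves C10 untouched.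

Step 14
Reactants: 19 (1R)-1-[(2S,4R,5R)-4-{[tert-butyl(dimethyl)silyl]oxy}-5-(prop-2-en-1-yl)oxolan-2-yl]hex-3-yn-1-ol
Product: 20 (1S)-1-[(2S,4R,5R)-4-{[tert-butyl(dimethyl)silyl]oxy}-5-(prop-2-en-1-yl)oxolan-2-yl]hex-3-yn-1-yl 4-nitrobenzoate
Conditions: 4-nitrobenzoic acid, PPh3, DIAD, toluene, 0 °C → rt
Reagents that add atoms: 4-nitrobenzoic acid, OC(=O)c1ccc(cc1)[N+](=O)[O-]
Why: Mitsunobu reaction, in which the carboxylate displaces the alkoxyphosphonium group at C10 by SN2 with inversion (R to S), giving the carbinol epimer from which a syn-directed epoxidation leads to the required C12/C13 configuration.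

Step 15
Reactants: 20 (1S)-1-[(2S,4R,5R)-4-{[tert-butyl(dimethyl)silyl]oxy}-5-(prop-2-en-1-yl)oxolan-2-yl]hex-3-yn-1-yl 4-nitrobenzoate
Product: 21 (1S)-1-[(2S,4R,5R)-4-{[tert-butyl(dimethyl)silyl]oxy}-5-(prop-2-en-1-yl)oxolan-2-yl]hex-3-yn-1-ol
Conditions: K2CO3 (cat.), MeOH, rt
Reagents that add atoms: none
Why: Base-catalysed transesterification removes the activated benzoate without touching the silyl ether or the C10 configuration.

Step 16
Reactants: 21 (1S)-1-[(2S,4R,5R)-4-{[tert-butyl(dimethyl)silyl]oxy}-5-(prop-2-en-1-yl)oxolan-2-yl]hex-3-yn-1-ol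
Product: 22 (1S,3Z)-1-[(2S,4R,5R)-4-{[tert-butyl(dimethyl)silyl]oxy}-5-(prop-2-en-1-yl)oxolan-2-yl]hex-3-en-1-ol
Conditions: H2 (1 atm, 1 equiv uptake), Pd on CaCO3 poisoned with Pb(OAc)2 (Lindlar catalyst), quinoline, EtOAc, rt
Reagents that add atoms: none
Why: Lindlar semihydrogenation adds H2 syn to the alkyne to give the Z-alkene, and the alkyne binds to the poisoned palladium much more strongly than the monosubstituted alkene, which should survive if uptake is stopped at one equivalent.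

Step 17
Reactants: 22 (1S,3Z)-1-[(2S,4R,5R)-4-{[tert-butyl(dimethyl)silyl]oxy}-5-(prop-2-en-1-yl)oxolan-2-yl]hex-3-en-1-ol
Product: 23 (1S)-1-[(2S,4R,5R)-4-{[tert-butyl(dimethyl)silyl]oxy}-5-(prop-2-en-1-yl)oxolan-2-yl]-2-[(2R,3S)-3-ethyloxiran-2-yl]ethan-1-ol
Conditions: VO(acac)2 (5 mol %), t-BuOOH, CH2Cl2, 0 °C → rt
Reagents that add atoms: tert-butyl hydroperoxide, CC(C)(C)OO
Why: Hydroxyl-directed vanadium-catalysed epoxidation of a homoallylic alcohol, in which the chair-like vanadate ester places the oxolane substituent on C10 equatorial and allylic strain of the Z-alkene fixes the C11–C12 rotamer, so the peroxide oxygen is delivered syn to the C10 oxygen and should give the (12R,13S)-cis-epoxide; the terminal alkene has no hydroxyl within reach and is left.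

Step 18
Reactants: 23 (1S)-1-[(2S,4R,5R)-4-{[tert-butyl(dimethyl)silyl]oxy}-5-(prop-2-en-1-yl)oxolan-2-yl]-2-[(2R,3S)-3-ethyloxiran-2-yl]ethan-1-ol
Product: 24 (1R)-1-[(2S,4R,5R)-4-{[tert-butyl(dimethyl)silyl]oxy}-5-(prop-2-en-1-yl)oxolan-2-yl]-2-[(2R,3S)-3-ethyloxiran-2-yl]ethyl acetate
Conditions: AcOH, PPh3, DIAD, THF, 0 °C → rt
Reagents that add atoms: acetic acid, CC(=O)O
Why: Mitsunobu esterification with acetic acid inverts C10 back to R by SN2 and installs the acetate in the same operation, so the C10 oxygen ends 1,3-anti to the epoxide, while epoxide, silyl ether and alkene are inert to the neutral redox conditions.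

Step 19
Reactants: 24 (1R)-1-[(2S,4R,5R)-4-{[tert-butyl(dimethyl)silyl]oxy}-5-(prop-2-en-1-yl)oxolan-2-yl]-2-[(2R,3S)-3-ethyloxiran-2-yl]ethyl acetate
Product: 27 (2R,3R,5R,6R,8S)-3-{[tert-butyl(dimethyl)silyl]oxy}-5-hydroxy-8-[(1S)-1-hydroxypropyl]-2-(prop-2-en-1-yl)oxocan-6-yl acetate, via bicyclic oxonium zwitterion 25 (not isolated), via acetoxonium zwitterion 26 (not isolated)
Conditions: BF3·OEt2 (1.1 equiv), CH2Cl2, −78 → −40 °C; then H2O, aqueous NaHCO3, 0 °C
Reagents that add atoms: water, O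
Why: Proposed new method: coordination of BF3 to the epoxide oxygen lets the oxolane oxygen displace it at C12 from the rear (5-exo-tet, inversion at C12), which closes a second five-membered ring and gives a cis-fused 1-oxoniabicyclo[3.3.0]octane with oxygen bonded to C6, C9 and C12 and the former epoxide oxygen held on C13 as a BF3 alkoxide. The carbonyl oxygen of the C10 acetate then attacks C9 anti to the O–C9 bond (5-exo-tet, inversion at C9), closing a 1,3-dioxolan-2-ylium ring and breaking the bond shared by the two five-membered rings, which thereby merge into the oxocane; water then hydrolyses the acetoxonium ion to the hydroxy acetate. The closest known reaction types are the bromonium-triggered expansion of alkenyl oxolanes to oxocanes through bicyclic trialkyloxonium ions opened by a neighbouring carbonyl group, and Lewis-acid epoxide-opening cascades terminated by ester or carbonate participation; here an epoxide replaces the bromonium ion as trigger. The configurations at C12 (S) and C9 (R) follow from the two SN2 inversions, that is from the epoxide set in step 17 and the oxolane set in step 10, while C6, C7, C10 and C13 are untouched, so the trans relationship of the substituents flanking the ether oxygen is carried over from precursors of normal ring size instead of being created on an eight-membered ring. The step needs the ether oxygen to open the epoxide faster than the acetate carbonyl and needs the oxonium ion to break at C9 and not at C6 or C12: the first is expected because the more basic ether oxygen closes a five-membered ring where the ester would have to close a six-membered one, and the second because only C9 has a vicinal acetate that can reach its rear side through a five-membered transition state.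

Step 20
Reactants: 27 (2R,3R,5R,6R,8S)-3-{[tert-butyl(dimethyl)silyl]oxy}-5-hydroxy-8-[(1S)-1-hydroxypropyl]-2-(prop-2-en-1-yl)oxocan-6-yl acetate
Product: 28 (2R,3R,5R,6R,8S)-8-[(1S)-1-(acetyloxy)propyl]-3-{[tert-butyl(dimethyl)silyl]oxy}-2-(prop-2-en-1-yl)oxocane-5,6-diyl diacetate
Conditions: Ac2O, pyridine, DMAP (cat.), CH2Cl2, rt
Reagents that add atoms: acetic anhydride, CC(=O)OC(C)=O
Why: DMAP-catalysed acylation esterifies the two free secondary hydroxyls, so every hydrolysis regioisomer of step 19 should converge on one triacetate with no change at any stereocentre.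

Step 21
Reactants: 28 (2R,3R,5R,6R,8S)-8-[(1S)-1-(acetyloxy)propyl]-3-{[tert-butyl(dimethyl)silyl]oxy}-2-(prop-2-en-1-yl)oxocane-5,6-diyl diacetate
Product: 29 (2R,3R,5R,6R,8S)-8-[(1S)-1-(acetyloxy)propyl]-3-{[tert-butyl(dimethyl)silyl]oxy}-2-(2-oxoethyl)oxocane-5,6-diyl diacetate
Conditions: O3, CH2Cl2, −78 °C; then PPh3, −78 °C → rt
Reagents that add atoms: ozone, [O-][O+]=O
Why: Ozonolysis with reductive work-up cleaves the only C=C bond left in the molecule to the C4 aldehyde under neutral conditions that spare the acetates and the silyl ether.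

Step 22
Reactants: 29 (2R,3R,5R,6R,8S)-8-[(1S)-1-(acetyloxy)propyl]-3-{[tert-butyl(dimethyl)silyl]oxy}-2-(2-oxoethyl)oxocane-5,6-diyl diacetate; 30 1,3-bis(triisopropylsilyl)propyne
Product: 31 (2R,3R,5R,6R,8S)-8-[(1S)-1-(acetyloxy)propyl]-3-{[tert-butyl(dimethyl)silyl]oxy}-2-[(2Z)-5-(triisopropylsilyl)pent-2-en-4-yn-1-yl]oxocane-5,6-diyl diacetate
Conditions: 30 (1.3 equiv), n-BuLi, THF, −20 °C; then 29, −78 °C → rt
Reagents that add atoms: 1,3-bis(triisopropylsilyl)propyne (30), CC(C)[Si](C(C)C)(C(C)C)CC#C[Si](C(C)C)(C(C)C)C(C)C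
Why: Peterson olefination, in which the lithiated bis-silyl propyne adds to the aldehyde and syn-elimination of silanolate from the kinetically preferred adduct of the bulky triisopropylsilyl carbanion should give the Z-enyne, the hindered stabilised anion adding to the aldehyde at −78 °C faster than it attacks the acetates.

Step 23
Reactants: 31 (2R,3R,5R,6R,8S)-8-[(1S)-1-(acetyloxy)propyl]-3-{[tert-butyl(dimethyl)silyl]oxy}-2-[(2Z)-5-(triisopropylsilyl)pent-2-en-4-yn-1-yl]oxocane-5,6-diyl diacetate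
Product: 32 (2R,3R,5R,6R,8S)-8-[(1S)-1-(acetyloxy)propyl]-3-hydroxy-2-[(2Z)-pent-2-en-4-yn-1-yl]oxocane-5,6-diyl diacetate (CNP0352372.1)
Conditions: Bu4NF, AcOH (1:1), THF, 0 °C → rt
Reagents that add atoms: none
Why: Fluoride cleaves both the alkynyl C–Si and the C7 O–Si bond, and acetic acid buffering should suppress acetate migration to the freed C7 hydroxyl and base-induced elimination.

Compound list
1 | (4R,5R)-2,2-dimethyl-1,3-dioxolane-4,5-dimethanol (2,3-O-isopropylidene-D-threitol) | OC[C@H]1OC(C)(C)O[C@@H]1CO | starting material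
2 | [(4R,5R)-5-({[tert-butyl(dimethyl)silyl]oxy}methyl)-2,2-dimethyl-1,3-dioxolan-4-yl]methanol | OC[C@H]1OC(C)(C)O[C@@H]1CO[Si](C)(C)C(C)(C)C | intermediate
3 | [(4R,5R)-5-({[tert-butyl(dimethyl)silyl]oxy}methyl)-2,2-dimethyl-1,3-dioxolan-4-yl]methyl trifluoromethanesulfonate | FC(F)(F)S(=O)(=O)OC[C@H]1OC(C)(C)O[C@@H]1CO[Si](C)(C)C(C)(C)C | intermediate
4 | vinylmagnesium bromide | C=C[Mg]Br | starting material
5 | tert-butyl(dimethyl){[(4R,5R)-2,2-dimethyl-5-(prop-2-en-1-yl)-1,3-dioxolan-4-yl]methoxy}silane | C=CC[C@H]1OC(C)(C)O[C@@H]1CO[Si](C)(C)C(C)(C)C | intermediate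
6 | [(4R,5R)-2,2-dimethyl-5-(prop-2-en-1-yl)-1,3-dioxolan-4-yl]methanol | C=CC[C@H]1OC(C)(C)O[C@@H]1CO | intermediate
7 | [(4R,5R)-2,2-dimethyl-5-(prop-2-en-1-yl)-1,3-dioxolan-4-yl]methyl trifluoromethanesulfonate | C=CC[C@H]1OC(C)(C)O[C@@H]1COS(=O)(=O)C(F)(F)F | intermediate
8 | tert-butyl(dimethyl)(prop-2-yn-1-yloxy)silane | C#CCO[Si](C)(C)C(C)(C)C | starting material
9 | tert-butyl(dimethyl)({4-[(4R,5R)-2,2-dimethyl-5-(prop-2-en-1-yl)-1,3-dioxolan-4-yl]but-2-yn-1-yl}oxy)silane | C=CC[C@H]1OC(C)(C)O[C@@H]1CC#CCO[Si](C)(C)C(C)(C)C | intermediate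
10 | 4-[(4R,5R)-2,2-dimethyl-5-(prop-2-en-1-yl)-1,3-dioxolan-4-yl]but-2-yn-1-ol | C=CC[C@H]1OC(C)(C)O[C@@H]1CC#CCO | intermediate
11 | (2E)-4-[(4R,5R)-2,2-dimethyl-5-(prop-2-en-1-yl)-1,3-dioxolan-4-yl]but-2-en-1-ol | C=CC[C@H]1OC(C)(C)O[C@@H]1C/C=C/CO | intermediate
12 | [(2R,3R)-3-{[(4R,5R)-2,2-dimethyl-5-(prop-2-en-1-yl)-1,3-dioxolan-4-yl]methyl}oxiran-2-yl]methanol | C=CC[C@H]1OC(C)(C)O[C@@H]1C[C@H]2O[C@@H]2CO | intermediate
13 | (2R,3R)-1-[(2R,3R)-3-(hydroxymethyl)oxiran-2-yl]hex-5-ene-2,3-diol | C=CC[C@@H](O)[C@H](O)C[C@H]1O[C@@H]1CO | intermediate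
14 | (2R,3R,5S)-5-[(1R)-1,2-dihydroxyethyl]-2-(prop-2-en-1-yl)oxolan-3-ol | C=CC[C@H]1O[C@H]([C@H](O)CO)C[C@H]1O | intermediate
15 | (2R)-2-hydroxy-2-[(2S,4R,5R)-4-hydroxy-5-(prop-2-en-1-yl)oxolan-2-yl]ethyl 4-methylbenzenesulfonate | C=CC[C@H]1O[C@H]([C@H](O)COS(=O)(=O)c2ccc(C)cc2)C[C@H]1O | intermediate
16 | (2R,3R,5S)-5-[(2R)-oxiran-2-yl]-2-(prop-2-en-1-yl)oxolan-3-ol | C=CC[C@H]1O[C@H]([C@H]2CO2)C[C@H]1O | intermediate
17 | tert-butyl(dimethyl){[(2R,3R,5S)-5-[(2R)-oxiran-2-yl]-2-(prop-2-en-1-yl)oxolan-3-yl]oxy}silane | C=CC[C@H]1O[C@H]([C@H]2CO2)C[C@H]1O[Si](C)(C)C(C)(C)C | intermediate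
18 | but-1-yne | CCC#C | starting material
19 | (1R)-1-[(2S,4R,5R)-4-{[tert-butyl(dimethyl)silyl]oxy}-5-(prop-2-en-1-yl)oxolan-2-yl]hex-3-yn-1-ol | C=CC[C@H]1O[C@H]([C@H](O)CC#CCC)C[C@H]1O[Si](C)(C)C(C)(C)C | intermediate
20 | (1S)-1-[(2S,4R,5R)-4-{[tert-butyl(dimethyl)silyl]oxy}-5-(prop-2-en-1-yl)oxolan-2-yl]hex-3-yn-1-yl 4-nitrobenzoate | C=CC[C@H]1O[C@H]([C@@H](OC(=O)c2ccc(cc2)[N+](=O)[O-])CC#CCC)C[C@H]1O[Si](C)(C)C(C)(C)C | intermediate
21 | (1S)-1-[(2S,4R,5R)-4-{[tert-butyl(dimethyl)silyl]oxy}-5-(prop-2-en-1-yl)oxolan-2-yl]hex-3-yn-1-ol | C=CC[C@H]1O[C@H]([C@@H](O)CC#CCC)C[C@H]1O[Si](C)(C)C(C)(C)C | intermediate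
22 | (1S,3Z)-1-[(2S,4R,5R)-4-{[tert-butyl(dimethyl)silyl]oxy}-5-(prop-2-en-1-yl)oxolan-2-yl]hex-3-en-1-ol | C=CC[C@H]1O[C@H]([C@@H](O)C/C=C\CC)C[C@H]1O[Si](C)(C)C(C)(C)C | intermediate
23 | (1S)-1-[(2S,4R,5R)-4-{[tert-butyl(dimethyl)silyl]oxy}-5-(prop-2-en-1-yl)oxolan-2-yl]-2-[(2R,3S)-3-ethyloxiran-2-yl]ethan-1-ol | C=CC[C@H]1O[C@H]([C@@H](O)C[C@H]2O[C@H]2CC)C[C@H]1O[Si](C)(C)C(C)(C)C | intermediate
24 | (1R)-1-[(2S,4R,5R)-4-{[tert-butyl(dimethyl)silyl]oxy}-5-(prop-2-en-1-yl)oxolan-2-yl]-2-[(2R,3S)-3-ethyloxiran-2-yl]ethyl acetate | C=CC[C@H]1O[C@H]([C@H](OC(C)=O)C[C@H]2O[C@H]2CC)C[C@H]1O[Si](C)(C)C(C)(C)C | intermediate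
25 | cis-fused 1-oxoniabicyclo[3.3.0]octane zwitterion: oxonium oxygen bonded to C6, C9 and C12; allyl on C6, silyloxy on C7, acetoxy on C10, 1-(trifluoroboranuidyloxy)propyl on C12; 6R,7R,9S,10R,12S,13S by target numbering | C=CC[C@@H]1[C@H](O[Si](C)(C)C(C)(C)C)C[C@@H]2[O+]1[C@@H](C[C@H]2OC(C)=O)[C@H](CC)O[B-](F)(F)F | intermediate
26 | oxocane carrying a 2-methyl-1,3-dioxolan-2-ylium ring fused across C9–C10 and a 1-(trifluoroboranuidyloxy)propyl group on C12; allyl on C6, silyloxy on C7; 6R,7R,9R,10R,12S,13S by target numbering | C=CC[C@H]1O[C@H]([C@H](CC)O[B-](F)(F)F)C[C@H]2[O+]=C(C)O[C@@H]2C[C@H]1O[Si](C)(C)C(C)(C)C | intermediate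
27 | (2R,3R,5R,6R,8S)-3-{[tert-butyl(dimethyl)silyl]oxy}-5-hydroxy-8-[(1S)-1-hydroxypropyl]-2-(prop-2-en-1-yl)oxocan-6-yl acetate | C=CC[C@H]1O[C@H]([C@H](CC)O)C[C@@H](OC(C)=O)[C@H](O)C[C@H]1O[Si](C)(C)C(C)(C)C | intermediate
28 | (2R,3R,5R,6R,8S)-8-[(1S)-1-(acetyloxy)propyl]-3-{[tert-butyl(dimethyl)silyl]oxy}-2-(prop-2-en-1-yl)oxocane-5,6-diyl diacetate | C=CC[C@H]1O[C@H]([C@H](CC)OC(C)=O)C[C@@H](OC(C)=O)[C@H](OC(C)=O)C[C@H]1O[Si](C)(C)C(C)(C)C | intermediate
29 | (2R,3R,5R,6R,8S)-8-[(1S)-1-(acetyloxy)propyl]-3-{[tert-butyl(dimethyl)silyl]oxy}-2-(2-oxoethyl)oxocane-5,6-diyl diacetate | O=CC[C@H]1O[C@H]([C@H](CC)OC(C)=O)C[C@@H](OC(C)=O)[C@H](OC(C)=O)C[C@H]1O[Si](C)(C)C(C)(C)C | intermediate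
30 | 1,3-bis(triisopropylsilyl)propyne | CC(C)[Si](C(C)C)(C(C)C)CC#C[Si](C(C)C)(C(C)C)C(C)C | starting material
31 | (2R,3R,5R,6R,8S)-8-[(1S)-1-(acetyloxy)propyl]-3-{[tert-butyl(dimethyl)silyl]oxy}-2-[(2Z)-5-(triisopropylsilyl)pent-2-en-4-yn-1-yl]oxocane-5,6-diyl diacetate | CC(C)[Si](C(C)C)(C(C)C)C#C/C=C\C[C@H]1O[C@H]([C@H](CC)OC(C)=O)C[C@@H](OC(C)=O)[C@H](OC(C)=O)C[C@H]1O[Si](C)(C)C(C)(C)C | intermediate
32 | (2R,3R,5R,6R,8S)-8-[(1S)-1-(acetyloxy)propyl]-3-hydroxy-2-[(2Z)-pent-2-en-4-yn-1-yl]oxocane-5,6-diyl diacetate (CNP0352372.1; 3Z,6R,7R,9R,10R,12S,13S by chain numbering) | C#C/C=C\C[C@H]1O[C@H]([C@H](CC)OC(C)=O)C[C@@H](OC(C)=O)[C@H](OC(C)=O)C[C@H]1O | target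

Total step count: 23. Longest linear sequence: 23 steps (1 to 32; compounds 4, 8, 18 and 30 are bought).

Steps most likely to fail

Step 19 (ring expansion). The acetate carbonyl or an outside nucleophile may open the activated epoxide before the ring oxygen does, or the oxonium ion may collapse by hydride shift or elimination instead of acetate-assisted cleavage at C9. The fallback uses the known bromonium version of the same ring expansion; it sets out from 19 and comes back at 28. Dissolving-metal reduction of the alkyne (Na, NH3(l), THF, −78 °C) should give the (1R,3E)-homoallylic alcohol F1, and acetylation (Ac2O, pyridine) the E-alkenyl acetate F2. Bromonium-triggered expansion (Et2SBr·SbCl5Br, MeNO2, −25 °C, then water) should then give the bromo hydroxy acetate F3: the ring oxygen bonds to C12 of the bromonium ion, the acetate opens the bicyclic oxonium ion at C9, and bromine sits on C13 anti to the new O–C12 bond. Acetylation gives the bromo diacetate F4, and SN2 displacement of the secondary bromide by acetate (CsOAc, 18-crown-6, toluene, 80 °C) inverts C13 to the (S)-acetate and delivers 28. The E-alkene is used so that anti addition followed by one inversion ends at the same C12/C13 configuration as the epoxide route; facial selectivity of the bromonium step rests on the substrate alone.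

Step 18 (Mitsunobu acetate installation). At the alkoxyphosphonium stage the neighbouring ring oxygen may displace the leaving group itself (retention or ring enlargement to an oxane), or elimination may outrun SN2 attack by the weakly acidic acetic acid, so inversion at C10 would be incomplete. The fallback avoids any substitution at C10; it sets out from 19 and comes back at 24. Lindlar semihydrogenation of 19 should give the (1R,3Z)-homoallylic alcohol F5. Epoxidation under reagent control with a vanadium catalyst carrying a chiral C2-symmetric bis-hydroxamic acid ligand (VO(OiPr)3, ligand, cumene hydroperoxide, toluene, 0 °C), with the ligand enantiomer chosen to deliver oxygen anti to the C10 hydroxyl against the substrate preference, would give the anti-epoxy alcohol F6. Plain acetylation (Ac2O, pyridine, DMAP) then gives 24.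

Step 22 (Peterson olefination). The basic lithium reagent may attack or enolise the acetates or trigger β-elimination of the ring oxygen from the β-alkoxy aldehyde, and Z-selectivity may erode. The fallback forms C3=C4 and C2–C3 separately; it sets out from 29 and comes back at 31. Stork–Zhao olefination (Ph3PCH2I iodide, NaN(SiMe3)2, THF/DMPU, −78 °C) should give the Z-vinyl iodide F7, and Sonogashira coupling with ethynyltri(propan-2-yl)silane (Pd(PPh3)4, CuI, Et3N, rt) joins C2–C3 with retention of the alkene geometry to give 31.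

Further compounds
F1 | step 19 | (1R,3E)-1-[(2S,4R,5R)-4-{[tert-butyl(dimethyl)silyl]oxy}-5-(prop-2-en-1-yl)oxolan-2-yl]hex-3-en-1-ol | C=CC[C@H]1O[C@H]([C@H](O)C/C=C/CC)C[C@H]1O[Si](C)(C)C(C)(C)C
F2 | step 19 | (1R,3E)-1-[(2S,4R,5R)-4-{[tert-butyl(dimethyl)silyl]oxy}-5-(prop-2-en-1-yl)oxolan-2-yl]hex-3-en-1-yl acetate | C=CC[C@H]1O[C@H]([C@H](OC(C)=O)C/C=C/CC)C[C@H]1O[Si](C)(C)C(C)(C)C
F3 | step 19 | (2R,3R,5R,6R,8S)-8-[(1R)-1-bromopropyl]-3-{[tert-butyl(dimethyl)silyl]oxy}-5-hydroxy-2-(prop-2-en-1-yl)oxocan-6-yl acetate | C=CC[C@H]1O[C@H]([C@@H](CC)Br)C[C@@H](OC(C)=O)[C@H](O)C[C@H]1O[Si](C)(C)C(C)(C)C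
F4 | step 19 | (2R,3R,5R,6R,8S)-8-[(1R)-1-bromopropyl]-3-{[tert-butyl(dimethyl)silyl]oxy}-2-(prop-2-en-1-yl)oxocane-5,6-diyl diacetate | C=CC[C@H]1O[C@H]([C@@H](CC)Br)C[C@@H](OC(C)=O)[C@H](OC(C)=O)C[C@H]1O[Si](C)(C)C(C)(C)C
F5 | step 18 | (1R,3Z)-1-[(2S,4R,5R)-4-{[tert-butyl(dimethyl)silyl]oxy}-5-(prop-2-en-1-yl)oxolan-2-yl]hex-3-en-1-ol | C=CC[C@H]1O[C@H]([C@H](O)C/C=C\CC)C[C@H]1O[Si](C)(C)C(C)(C)C
F6 | step 18 | (1R)-1-[(2S,4R,5R)-4-{[tert-butyl(dimethyl)silyl]oxy}-5-(prop-2-en-1-yl)oxolan-2-yl]-2-[(2R,3S)-3-ethyloxiran-2-yl]ethan-1-ol | C=CC[C@H]1O[C@H]([C@H](O)C[C@H]2O[C@H]2CC)C[C@H]1O[Si](C)(C)C(C)(C)C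
F7 | step 22 | (2R,3R,5R,6R,8S)-8-[(1S)-1-(acetyloxy)propyl]-3-{[tert-butyl(dimethyl)silyl]oxy}-2-[(2Z)-3-iodoprop-2-en-1-yl]oxocane-5,6-diyl diacetate | I/C=C\C[C@H]1O[C@H]([C@H](CC)OC(C)=O)C[C@@H](OC(C)=O)[C@H](OC(C)=O)C[C@H]1O[Si](C)(C)C(C)(C)C
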